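**Plan**

- Retrosynthesis: the two aryl O–S bonds at O3' and O4' are cut first (the catechol is carried earlier as a diphenylmethylene ketal), then the O1–C2 bond of ring C, then the C2–C3 bond. This leads back to 4,6-dihydroxybenzofuran-3(2H)-one and 3,4-dihydroxybenzaldehyde.
- Enabling feature: ring C is a 3-hydroxy-4-pyranone (O1, C2, C3–OH, C4=O). It is the ring-enlarged isomer, richer by one oxygen, of a 2-benzylidenebenzofuran-3-one in which C4 is the furanone carbonyl, C3 is the furanone C2 that carries O1, and C2 is the benzylidene carbon. Moving O1 from C3 to C2 and placing a hydroxyl on C3 gives ring C.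
- Forward order: ketalisation of the ring B aldehyde; aldol condensation onto the ring A furanone (C2–C3); acetylation and bromine addition; alkaline enlargement of the furanone to ring C (O1–C2); benzylation of O3 and O7, ketal removal, sulfation of O3' and O4', hydrogenolysis.
- Stereochemistry: the target has no stereocentre. The Z alkene of the aurone and the two stereocentres of the dibromide are transient and are erased in the ring enlargement.

Key step: step 5

Remark: the target is drawn as the free bis(hydrogen sulfate), so 14 and 15 are written as free acids. In the flask they would be carried as ammonium or sodium salts, and 15 would be released on a sulfonic acid resin (proton form) in the cold directly before use, because aryl hydrogen sulfates solvolyse under their own acidity.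

**Step 1**
Reactants: 1 3,4-dihydroxybenzaldehyde; 2 dichlorodiphenylmethane
Product: 3 2,2-diphenyl-1,3-benzodioxole-5-carbaldehyde
Conditions: Ph2O, 175 °C, 30 min, N2 sweep
Reagents that add atoms: none
Why: Catechol ketalisation by double nucleophilic substitution at the gem-dichloride, driven by loss of HCl at high temperature, is the standard way to install a diphenylmethylene ketal and leaves the aldehyde untouched.

**Step 2**
Reactants: 4 4,6-dihydroxy-1-benzofuran-3(2H)-one; 3 2,2-diphenyl-1,3-benzodioxole-5-carbaldehyde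
Product: 6 (2Z)-2-[(2,2-diphenyl-1,3-benzodioxol-5-yl)methylidene]-4,6-dihydroxy-1-benzofuran-3(2H)-one, via aldol adduct 5 (not isolated)
Conditions: KOH (50% aq.), MeOH, 60 °C, Ar; then AcOH to pH 5, 0 °C
Reagents that add atoms: none
Why: In this Claisen–Schmidt aldol condensation the acidic C2 methylene of the furanone adds to the non-enolisable aldehyde and E1cB dehydration of 5 gives the conjugated aurone, whose Z geometry (aryl syn to O1) is the thermodynamic one; the ketal is stable to base and to the mild acidic quench.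

**Step 3**
Reactants: 6 (2Z)-2-[(2,2-diphenyl-1,3-benzodioxol-5-yl)methylidene]-4,6-dihydroxy-1-benzofuran-3(2H)-one
Product: 7 (2Z)-2-[(2,2-diphenyl-1,3-benzodioxol-5-yl)methylidene]-3-oxo-2,3-dihydro-1-benzofuran-4,6-diyl diacetate
Conditions: Ac2O, pyridine, DMAP (cat.), 0 °C to rt
Reagents that add atoms: acetic anhydride, CC(=O)OC(C)=O
Why: DMAP-catalysed O-acylation of both phenols makes ring A electron-poor, so that bromine in the next step has no reason to substitute C5 or C7.

**Step 4**
Reactants: 7 (2Z)-2-[(2,2-diphenyl-1,3-benzodioxol-5-yl)methylidene]-3-oxo-2,3-dihydro-1-benzofuran-4,6-diyl diacetate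
Product: 8 2-bromo-2-[bromo(2,2-diphenyl-1,3-benzodioxol-5-yl)methyl]-3-oxo-2,3-dihydro-1-benzofuran-4,6-diyl diacetate (racemic, mixture of diastereomers)
Conditions: Br2 (1.05 equiv), CHCl3, 0 °C, dark; evaporate, use crude
Reagents that add atoms: bromine, BrBr
Why: Electrophilic addition of bromine to the exocyclic enol ether/styrene double bond is the first half of the Auwers sequence; ring A is deactivated by its two acetoxy groups and the ketone, ring B by conjugation to the enone, and the two new stereocentres need no control because both vanish in step 5.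

**Step 5**
Reactants: 8 2-bromo-2-[bromo(2,2-diphenyl-1,3-benzodioxol-5-yl)methyl]-3-oxo-2,3-dihydro-1-benzofuran-4,6-diyl diacetate
Product: 11 2-(2,2-diphenyl-1,3-benzodioxol-5-yl)-3,5,7-trihydroxy-4H-chromen-4-one, via bromo diketone 9 (not isolated), via chromane-3,4-dione 10 (not isolated)
Conditions: KOH (0.5 M aq., 8 equiv), EtOH, Ar, 0 °C to rt; then AcOH to pH 5
Reagents that add atoms: potassium hydroxide, [K+].[OH-]
Why: Hydroxide cleaves both aryl acetates and replaces the labile bromide at the furanone C2 (an α-bromo ether, ionised with help from O1), and the resulting hemiketal collapses to the aryl 1,2-diketone 9 with release of a ring A phenoxide. That phenoxide displaces the benzylic bromide in a 6-exo-tet closure that forms the O1–C2 bond and gives chromane-3,4-dione 10, whose enolisation to the aromatic 3-hydroxy-4-pyranone 11 makes the sequence irreversible and leaves the hydroxide oxygen on C3. The closest known reaction type is the Auwers flavonol synthesis, the alkali-induced ring enlargement of aurone dibromides. No stereocentre is created, since the C2 centre of 10 is lost on enolisation and both centres of 8 disappear. The step needs O-alkylation at the benzylic carbon to outrun dehydrobromination to a bromoaurone, loss of bromine back to the aurone and benzilic acid rearrangement of 9. This is secured by the intramolecular closure, by the electron-rich ring B whose para oxygen loosens the benzylic C–Br bond, and by the symmetry of the 2,4,6-trioxygenated ring, so that either ortho phenoxide gives the same ring C; the ketal is inert to base and air is excluded to protect the phenoxides.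

**Step 6**
Reactants: 11 2-(2,2-diphenyl-1,3-benzodioxol-5-yl)-3,5,7-trihydroxy-4H-chromen-4-one
Product: 12 3,7-bis(benzyloxy)-2-(2,2-diphenyl-1,3-benzodioxol-5-yl)-5-hydroxy-4H-chromen-4-one
Conditions: BnBr (2.2 equiv), K2CO3 (2.5 equiv), DMF, 0 °C to rt
Reagents that add atoms: benzyl bromide, BrCc1ccccc1
Why: In this Williamson etherification the 7-OH (vinylogous acid) and the enolic 3-OH are the most acidic and nucleophilic hydroxyls, whereas the 5-OH is locked in a hydrogen bond to the C4 carbonyl and is not alkylated by K2CO3 at room temperature.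

**Step 7**
Reactants: 12 3,7-bis(benzyloxy)-2-(2,2-diphenyl-1,3-benzodioxol-5-yl)-5-hydroxy-4H-chromen-4-one
Product: 13 3,7-bis(benzyloxy)-2-(3,4-dihydroxyphenyl)-5-hydroxy-4H-chromen-4-one
Conditions: AcOH/H2O (4:1), reflux
Reagents that add atoms: none
Why: Acid-catalysed ketal hydrolysis proceeds through the stabilised diphenyl oxocarbenium ion and releases benzophenone, while benzyl ethers and the chromone are inert to aqueous acetic acid.

**Step 8**
Reactants: 13 3,7-bis(benzyloxy)-2-(3,4-dihydroxyphenyl)-5-hydroxy-4H-chromen-4-one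
Product: 14 4-[3,7-bis(benzyloxy)-5-hydroxy-4-oxo-4H-chromen-2-yl]-1,2-phenylene bis(hydrogen sulfate)
Conditions: SO3·NMe3 (8 equiv), Et3N, DMF, 50 °C; then sulfonic acid resin (sodium form), C18 silica
Reagents that add atoms: sulfur trioxide trimethylamine complex, C[N+](C)(C)S(=O)(=O)[O-]
Why: O-sulfonation of phenols by an amine–SO3 complex takes place at the two free ring B hydroxyls, the chelated 5-OH being far less nucleophilic, and the excess of reagent with gentle warming should push the slower second sulfation next to the first sulfate.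

**Step 9**
Reactants: 14 4-[3,7-bis(benzyloxy)-5-hydroxy-4-oxo-4H-chromen-2-yl]-1,2-phenylene bis(hydrogen sulfate)
Product: 15 4-(3,5,7-trihydroxy-4-oxo-4H-chromen-2-yl)-1,2-phenylene bis(hydrogen sulfate)
Conditions: H2 (1 atm), Pd/C (10% Pd on carbon), MeOH/THF, rt; then sulfonic acid resin (proton form), 0 °C, freeze-dry
Reagents that add atoms: none
Why: Heterogeneous hydrogenolysis removes both benzyl ethers, while aryl sulfate monoester anions, the chromone C2=C3 bond and the aromatic rings are not reduced at 1 atm and room temperature.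

**Compound list**

1 | 3,4-dihydroxybenzaldehyde | O=Cc1ccc(O)c(O)c1 | starting material
2 | dichlorodiphenylmethane | ClC(Cl)(c1ccccc1)c1ccccc1 | starting material
3 | 2,2-diphenyl-1,3-benzodioxole-5-carbaldehyde | O=Cc1ccc2OC(c3ccccc3)(c3ccccc3)Oc2c1 | intermediate
4 | 4,6-dihydroxy-1-benzofuran-3(2H)-one | O=C1COc2cc(O)cc(O)c12 | starting material
5 | 2-[(2,2-diphenyl-1,3-benzodioxol-5-yl)(hydroxy)methyl]-4,6-dihydroxy-1-benzofuran-3(2H)-one (aldol adduct, diastereomer mixture, not isolated) | O=C1C(C(O)c2ccc3OC(c4ccccc4)(c4ccccc4)Oc3c2)Oc2cc(O)cc(O)c12 | intermediate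
6 | (2Z)-2-[(2,2-diphenyl-1,3-benzodioxol-5-yl)methylidene]-4,6-dihydroxy-1-benzofuran-3(2H)-one | O=C1c2c(O)cc(O)cc2O/C1=C\c1ccc2OC(c3ccccc3)(c3ccccc3)Oc2c1 | intermediate
7 | (2Z)-2-[(2,2-diphenyl-1,3-benzodioxol-5-yl)methylidene]-3-oxo-2,3-dihydro-1-benzofuran-4,6-diyl diacetate | CC(=O)Oc1cc(OC(C)=O)c2C(=O)/C(=C/c3ccc4OC(c5ccccc5)(c5ccccc5)Oc4c3)Oc2c1 | intermediate
8 | 2-bromo-2-[bromo(2,2-diphenyl-1,3-benzodioxol-5-yl)methyl]-3-oxo-2,3-dihydro-1-benzofuran-4,6-diyl diacetate (racemic, diastereomer mixture) | CC(=O)Oc1cc(OC(C)=O)c2C(=O)C(Br)(C(Br)c3ccc4OC(c5ccccc5)(c5ccccc5)Oc4c3)Oc2c1 | intermediate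
9 | 3-bromo-3-(2,2-diphenyl-1,3-benzodioxol-5-yl)-1-(2,4,6-trihydroxyphenyl)propane-1,2-dione (present as its phenoxide, not isolated) | O=C(C(=O)C(Br)c1ccc2OC(c3ccccc3)(c3ccccc3)Oc2c1)c1c(O)cc(O)cc1O | intermediate
10 | 2-(2,2-diphenyl-1,3-benzodioxol-5-yl)-5,7-dihydroxy-2H-chromene-3,4-dione (racemic, not isolated) | O=C1C(=O)c2c(O)cc(O)cc2OC1c1ccc2OC(c3ccccc3)(c3ccccc3)Oc2c1 | intermediate
11 | 2-(2,2-diphenyl-1,3-benzodioxol-5-yl)-3,5,7-trihydroxy-4H-chromen-4-one | O=c1c(O)c(-c2ccc3OC(c4ccccc4)(c4ccccc4)Oc3c2)oc2cc(O)cc(O)c12 | intermediate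
12 | 3,7-bis(benzyloxy)-2-(2,2-diphenyl-1,3-benzodioxol-5-yl)-5-hydroxy-4H-chromen-4-one | O=c1c(OCc2ccccc2)c(-c2ccc3OC(c4ccccc4)(c4ccccc4)Oc3c2)oc2cc(OCc3ccccc3)cc(O)c12 | intermediate
13 | 3,7-bis(benzyloxy)-2-(3,4-dihydroxyphenyl)-5-hydroxy-4H-chromen-4-one | O=c1c(OCc2ccccc2)c(-c2ccc(O)c(O)c2)oc2cc(OCc3ccccc3)cc(O)c12 | intermediate
14 | 4-[3,7-bis(benzyloxy)-5-hydroxy-4-oxo-4H-chromen-2-yl]-1,2-phenylene bis(hydrogen sulfate) | O=c1c(OCc2ccccc2)c(-c2ccc(OS(=O)(=O)O)c(OS(=O)(=O)O)c2)oc2cc(OCc3ccccc3)cc(O)c12 | intermediate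
15 | 4-(3,5,7-trihydroxy-4-oxo-4H-chromen-2-yl)-1,2-phenylene bis(hydrogen sulfate) | O=c1c(O)c(-c2ccc(OS(=O)(=O)O)c(OS(=O)(=O)O)c2)oc2cc(O)cc(O)c12 | target

Total step count: 9
Longest linear sequence: 9 steps (1 to 15; 2 and 4 enter at steps 1 and 2)

**Steps most likely to fail**

Step 5 (ring enlargement). Base-induced dehydrobromination or loss of bromine back to the aurone, or benzilic acid rearrangement of the opened diketone, may outrun the phenoxide closure. A ring A that becomes a bis-phenoxide after acetate loss is the recognised weak spot of this ring enlargement. The fallback builds ring C by Algar–Flynn–Oyamada oxidative cyclisation instead; it sets out from 3 and comes back at 15.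
- Claisen–Schmidt condensation of 3 with commercial 1-[2,4-bis(benzyloxy)-6-hydroxyphenyl]ethanone (KOH, EtOH, rt) should give (E)-1-[2,4-bis(benzyloxy)-6-hydroxyphenyl]-3-(2,2-diphenyl-1,3-benzodioxol-5-yl)prop-2-en-1-one F1.
- Alkaline H2O2 (NaOH, MeOH/THF, 0 °C) should convert it into 5,7-bis(benzyloxy)-2-(2,2-diphenyl-1,3-benzodioxol-5-yl)-3-hydroxy-4H-chromen-4-one F2.
- Benzylation at O3 (BnBr, K2CO3, DMF) should give 3,5,7-tris(benzyloxy)-2-(2,2-diphenyl-1,3-benzodioxol-5-yl)-4H-chromen-4-one F3.
- Aqueous acetic acid at reflux should free the catechol, giving 3,5,7-tris(benzyloxy)-2-(3,4-dihydroxyphenyl)-4H-chromen-4-one F4.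
- SO3·NMe3/Et3N in DMF should give 4-[3,5,7-tris(benzyloxy)-4-oxo-4H-chromen-2-yl]-1,2-phenylene bis(hydrogen sulfate) F5, and hydrogenolysis over Pd/C then returns to the route at 15.

Step 4 (bromine addition). Electrophilic substitution of the electron-rich ring B, which is no longer conjugated once the alkene has reacted, or ketal cleavage by adventitious HBr may compete with clean addition. The fallback deactivates ring B with acetates and postpones the ketal until after the ring enlargement; it sets out from 4 and 1 and comes back at 11.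
- Acid-mediated aldol condensation of 4 with 1 (HCl, AcOH, rt) should give (2Z)-2-(3,4-dihydroxybenzylidene)-4,6-dihydroxy-1-benzofuran-3(2H)-one F6.
- Ac2O/pyridine should give its tetraacetate, (2Z)-2-(3,4-diacetoxybenzylidene)-3-oxo-2,3-dihydro-1-benzofuran-4,6-diyl diacetate F7.
- Br2 in CHCl3 should give 2-bromo-2-[bromo(3,4-diacetoxyphenyl)methyl]-3-oxo-2,3-dihydro-1-benzofuran-4,6-diyl diacetate F8.
- Aqueous ethanolic KOH under argon should give 2-(3,4-dihydroxyphenyl)-3,5,7-trihydroxy-4H-chromen-4-one F9.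
- Heating F9 with 2 in Ph2O at 175 °C then ketalises the catechol and returns to the route at 11.

Step 8 (bis-sulfation). The second sulfation may stall next to the first sulfate anion, or forcing conditions may spread sulfation to O5. The fallback uses neutral, chromatographable sulfate diesters; it sets out from 13 and comes back at 14.
- 2,2,2-Trichloroethyl chlorosulfate (ClS(=O)(=O)OCC(Cl)(Cl)Cl, 2.2 equiv), Et3N and DMAP in THF should give 4-[3,7-bis(benzyloxy)-5-hydroxy-4-oxo-4H-chromen-2-yl]-1,2-phenylene bis(2,2,2-trichloroethyl) bis(sulfate) F10.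
- Zn dust and HCO2NH4 in MeOH then cleave the trichloroethyl groups by reductive elimination and return to the route at 14.

**Further compounds**

F1 | step 5 | (E)-1-[2,4-bis(benzyloxy)-6-hydroxyphenyl]-3-(2,2-diphenyl-1,3-benzodioxol-5-yl)prop-2-en-1-one | O=C(/C=C/c1ccc2OC(c3ccccc3)(c3ccccc3)Oc2c1)c1c(O)cc(OCc2ccccc2)cc1OCc1ccccc1
F2 | step 5 | 5,7-bis(benzyloxy)-2-(2,2-diphenyl-1,3-benzodioxol-5-yl)-3-hydroxy-4H-chromen-4-one | O=c1c(O)c(-c2ccc3OC(c4ccccc4)(c4ccccc4)Oc3c2)oc2cc(OCc3ccccc3)cc(OCc3ccccc3)c12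
F3 | step 5 | 3,5,7-tris(benzyloxy)-2-(2,2-diphenyl-1,3-benzodioxol-5-yl)-4H-chromen-4-one | O=c1c(OCc2ccccc2)c(-c2ccc3OC(c4ccccc4)(c4ccccc4)Oc3c2)oc2cc(OCc3ccccc3)cc(OCc3ccccc3)c12
F4 | step 5 | 3,5,7-tris(benzyloxy)-2-(3,4-dihydroxyphenyl)-4H-chromen-4-one | O=c1c(OCc2ccccc2)c(-c2ccc(O)c(O)c2)oc2cc(OCc3ccccc3)cc(OCc3ccccc3)c12
F5 | step 5 | 4-[3,5,7-tris(benzyloxy)-4-oxo-4H-chromen-2-yl]-1,2-phenylene bis(hydrogen sulfate) | O=c1c(OCc2ccccc2)c(-c2ccc(OS(=O)(=O)O)c(OS(=O)(=O)O)c2)oc2cc(OCc3ccccc3)cc(OCc3ccccc3)c12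
F6 | step 4 | (2Z)-2-(3,4-dihydroxybenzylidene)-4,6-dihydroxy-1-benzofuran-3(2H)-one | O=C1c2c(O)cc(O)cc2O/C1=C\c1ccc(O)c(O)c1
F7 | step 4 | (2Z)-2-(3,4-diacetoxybenzylidene)-3-oxo-2,3-dihydro-1-benzofuran-4,6-diyl diacetate | CC(=O)Oc1cc(OC(C)=O)c2C(=O)/C(=C/c3ccc(OC(C)=O)c(OC(C)=O)c3)Oc2c1
F8 | step 4 | 2-bromo-2-[bromo(3,4-diacetoxyphenyl)methyl]-3-oxo-2,3-dihydro-1-benzofuran-4,6-diyl diacetate | CC(=O)Oc1cc(OC(C)=O)c2C(=O)C(Br)(C(Br)c3ccc(OC(C)=O)c(OC(C)=O)c3)Oc2c1
F9 | step 4 | 2-(3,4-dihydroxyphenyl)-3,5,7-trihydroxy-4H-chromen-4-one | O=c1c(O)c(-c2ccc(O)c(O)c2)oc2cc(O)cc(O)c12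
F10 | step 8 | 4-[3,7-bis(benzyloxy)-5-hydroxy-4-oxo-4H-chromen-2-yl]-1,2-phenylene bis(2,2,2-trichloroethyl) bis(sulfate) | O=c1c(OCc2ccccc2)c(-c2ccc(OS(=O)(=O)OCC(Cl)(Cl)Cl)c(OS(=O)(=O)OCC(Cl)(Cl)Cl)c2)oc2cc(OCc3ccccc3)cc(O)c12
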